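**Plan**

1. Retrosynthesis: the sulfate O–S bond and the sulfonyl mask on the central amine are removed first. The ring is then opened at the bond between the amide nitrogen of the ring-A (caffeoyl) arm and the terminal CH2 of the four-carbon chain, after raising that carbon to the alkyne level, giving an open-chain primary cinnamamide that carries an N-but-3-ynyl sulfonamide.
2. The chain is cut further at the central N–CH2 bond of the four-carbon arm (Mitsunobu), the ring-B cinnamoyl amide C–N bond, the ring-B side-chain C=C (Knoevenagel–Doebner), the diaryl ether C–O bond (SNAr) and the ring-A side-chain C=C (Horner–Wadsworth–Emmons).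
3. Forward: ring-A side chain, diaryl ether, ring-B acid, then the triamine chain is grown on it one nitrogen at a time, so its three nitrogens are never equivalent. The only ring, the 24-membered macrocycle, is closed by adding the primary amide N–H across the terminal alkyne.
4. Enabling feature: between the ring-A amide nitrogen and the central nitrogen lies an unbranched (CH2)4 chain, so its last carbon can enter as a terminal alkyne carbon. The enamide C=C formed is the only electron-rich alkene in the macrocycle (both cinnamoyl C=C bonds are conjugated to C=O), so ionic hydrogenation can saturate it alone.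
5. Stereochemistry: there are no stereocentres. The two E alkenes come from the Horner–Wadsworth–Emmons and Knoevenagel–Doebner steps and are not touched afterwards (light excluded); the transient enamide geometry is erased.

Key step: step 8

Remark on the chemistry: the target is drawn with a free secondary amine and a hydrogen sulfate and should be isolated as the corresponding inner salt, which is the same compound; ring A is the 1,3,4-trisubstituted benzene ring and ring B the para-disubstituted one.

**Route**

Step 1
Reactants: 1 3,4-dihydroxybenzaldehyde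
Product: 2 3-hydroxy-4-[(4-methoxybenzyl)oxy]benzaldehyde
Conditions: 4-methoxybenzyl chloride (1.05 equiv), NaHCO3 (1.3 equiv), NaI (0.2 equiv), DMF, 40 °C
Reagents that add atoms: 4-methoxybenzyl chloride, COc1ccc(CCl)cc1
Why: Williamson etherification under weak-base control: only the 4-hydroxyl, para to the formyl group and therefore the more acidic one, is ionised by NaHCO3, so alkylation should occur there and leave the 3-hydroxyl free.

Step 2
Reactants: 2 3-hydroxy-4-[(4-methoxybenzyl)oxy]benzaldehyde; 3 diethyl (2-amino-2-oxoethyl)phosphonate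
Product: 4 (E)-3-{3-hydroxy-4-[(4-methoxybenzyl)oxy]phenyl}prop-2-enamide
Conditions: KOtBu (2.2 equiv), THF, 0 °C to rt; then 1 M HCl
Reagents that add atoms: none
Why: Horner–Wadsworth–Emmons olefination: the amide-stabilised phosphonate anion adds reversibly to the aldehyde of the phenoxide and eliminates through the more stable anti oxaphosphetane, which should give the E alkene and the primary amide in one step.

Step 3
Reactants: 4 (E)-3-{3-hydroxy-4-[(4-methoxybenzyl)oxy]phenyl}prop-2-enamide; 5 4-fluorobenzaldehyde
Product: 6 (E)-3-{3-(4-formylphenoxy)-4-[(4-methoxybenzyl)oxy]phenyl}prop-2-enamide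
Conditions: K2CO3, DMF, 110 °C
Reagents that add atoms: none
Why: Nucleophilic aromatic substitution (addition–elimination): the phenoxide of 4 attacks the fluorine-bearing carbon activated by the para-formyl group, and the non-ionised primary amide should not compete.

Step 4
Reactants: 6 (E)-3-{3-(4-formylphenoxy)-4-[(4-methoxybenzyl)oxy]phenyl}prop-2-enamide; 7 malonic acid
Product: 9 (E)-3-(4-{5-[(E)-3-amino-3-oxoprop-1-enyl]-2-[(4-methoxybenzyl)oxy]phenoxy}phenyl)prop-2-enoic acid, via arylidenemalonic acid 8 (not isolated)
Conditions: pyridine, piperidine (cat.), 90 °C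
Reagents that add atoms: none
Why: Knoevenagel–Doebner condensation: piperidine-catalysed condensation with malonic acid is followed by decarboxylation in hot pyridine, which should deliver the E cinnamic acid under thermodynamic control without touching the amide or the ethers.

Step 5
Reactants: 10 propane-1,3-diamine
Product: 11 N-(3-aminopropyl)-2-nitrobenzenesulfonamide
Conditions: 10 (5 equiv), CH2Cl2, 0 °C, slow addition of the sulfonyl chloride
Reagents that add atoms: 2-nitrobenzenesulfonyl chloride, O=[N+]([O-])c1ccccc1S(=O)(=O)Cl
Why: Sulfonylation of an amine with a sulfonyl chloride; the large excess of the symmetrical diamine should restrict reaction to one nitrogen and also binds the HCl.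

Step 6
Reactants: 9 (E)-3-(4-{5-[(E)-3-amino-3-oxoprop-1-enyl]-2-[(4-methoxybenzyl)oxy]phenoxy}phenyl)prop-2-enoic acid; 11 N-(3-aminopropyl)-2-nitrobenzenesulfonamide
Product: 12 (E)-3-(4-{5-[(E)-3-amino-3-oxoprop-1-enyl]-2-[(4-methoxybenzyl)oxy]phenoxy}phenyl)-N-{3-[(2-nitrophenyl)sulfonylamino]propyl}prop-2-enamide
Conditions: EDC·HCl (N-(3-dimethylaminopropyl)-N'-ethylcarbodiimide hydrochloride), HOBt, DMF, 0 °C to rt
Reagents that add atoms: none
Why: Carbodiimide/HOBt amide coupling: the primary alkylamine of 11 is far more nucleophilic than its sulfonamide N–H or the primary amide of 9, so a single new amide should form.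

Step 7
Reactants: 12 (E)-3-(4-{5-[(E)-3-amino-3-oxoprop-1-enyl]-2-[(4-methoxybenzyl)oxy]phenoxy}phenyl)-N-{3-[(2-nitrophenyl)sulfonylamino]propyl}prop-2-enamide; 13 but-3-yn-1-ol
Product: 14 (E)-3-(4-{5-[(E)-3-amino-3-oxoprop-1-enyl]-2-[(4-methoxybenzyl)oxy]phenoxy}phenyl)-N-(3-{but-3-ynyl[(2-nitrophenyl)sulfonyl]amino}propyl)prop-2-enamide
Conditions: PPh3, DIAD, THF/DMF, 0 °C to rt
Reagents that add atoms: none
Why: Mitsunobu N-alkylation of a 2-nitrobenzenesulfonamide: this N–H is the only one acidic enough to protonate the betaine, so the primary alcohol should be displaced at that nitrogen alone, which places the four-carbon arm on the central nitrogen.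

Step 8
Reactants: 14 (E)-3-(4-{5-[(E)-3-amino-3-oxoprop-1-enyl]-2-[(4-methoxybenzyl)oxy]phenoxy}phenyl)-N-(3-{but-3-ynyl[(2-nitrophenyl)sulfonyl]amino}propyl)prop-2-enamide
Product: 15 macrocyclic (Z)-enamide: the 24-membered ring of the target with a C3=C4 double bond in the four-carbon chain (counted from the central nitrogen); central nitrogen bearing 2-nitrobenzenesulfonyl; ring A 4-O-(4-methoxybenzyl)
Conditions: Ru(cod)(2-methylallyl)2 (10 mol%; cod = 1,5-cyclooctadiene), 1,4-bis(dicyclohexylphosphino)butane (12 mol%), Yb(OTf)3 (8 mol%), DMF, H2O (3 equiv), 60 °C, slow addition of 14 to 2 mM, dark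
Reagents that add atoms: none
Why: Proposed new method: ring-closing (macrocyclising) form of the ruthenium-catalysed anti-Markovnikov hydroamidation of terminal alkynes, whose closest known relative is the intermolecular addition of primary amides (cinnamamide included) to 1-alkynes that gives (Z)-N-alk-1-enyl amides. Mechanistically the phosphine-ligated ruthenium should convert the terminal alkyne of 14 into a vinylidene whose electrophilic α-carbon (the former ≡CH carbon) is attacked by the ruthenium-bound amidate of the primary cinnamamide; protonolysis of the alkenyl–ruthenium bond then releases the secondary enamide and so makes the N–CH= bond that closes the ring. The one ring formed, the 24-membered macrolactam, closes in a formal 24-endo-dig mode because both alkyne carbons end up in the ring. No stereocentre is created; the Z enamide geometry expected from catalyst control is of no consequence because step 9 saturates this C=C. The step needs anti-Markovnikov regioselectivity, which the vinylidene pathway open only to the terminal alkyne secures, and N–H chemoselectivity, which the substrate secures because the central nitrogen is a fully substituted sulfonamide and the only other N–H, the secondary ring-B cinnamamide, could close only a strained nine-membered ring. Ring closure should prevail over oligomerisation under slow addition because the bent diaryl ether and the two rigid E-cinnamoyl arms hold the chain ends on the same side.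

Step 9
Reactants: 15 macrocyclic (Z)-enamide
Product: 17 macrocyclic phenol: the saturated 24-membered bis-cinnamamide ring of the target with free ring-A 4-hydroxyl; central nitrogen bearing 2-nitrobenzenesulfonyl, via PMB-protected saturated macrolactam 16 (not isolated)
Conditions: Et3SiH (6 equiv), TFA (5 equiv), CH2Cl2, 0 °C; then TFA/CH2Cl2 1:4, rt
Reagents that add atoms: none
Why: Ionic hydrogenation followed by acidolysis: TFA protonates the electron-rich enamide at its β-carbon to an N-acyliminium ion that Et3SiH reduces while the two electron-poor cinnamoyl alkenes are not protonated, and the higher acid concentration then ionises the 4-methoxybenzyl ether, whose cation the silane traps.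

Step 10
Reactants: 17 macrocyclic phenol
Product: 18 sodium salt of the ring-A 4-O-sulfate of 17 (central nitrogen still bearing 2-nitrobenzenesulfonyl)
Conditions: SO3·pyridine (5 equiv), pyridine, rt; then aq. NaHCO3, C18 chromatography
Reagents that add atoms: sulfur trioxide–pyridine complex, O=S(=O)=O.c1ccncc1; sodium hydrogen carbonate, [Na+].OC([O-])=O
Why: O-sulfation of a phenol with a sulfur trioxide–amine complex; the amide N–H groups and the fully substituted sulfonamide nitrogen should not react, which is why the amine is still masked at this stage.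

Step 11
Reactants: 18 sodium salt of the ring-A 4-O-sulfate
Product: 19 target macrocycle CID124202369 (inner salt of the secondary amine and the aryl hydrogen sulfate)
Conditions: PhSH (3 equiv), K2CO3 (4 equiv), DMF, rt; then AcOH to pH 6, reversed-phase HPLC
Reagents that add atoms: none
Why: Thiolate-mediated cleavage of the 2-nitrobenzenesulfonamide by nucleophilic aromatic substitution (Meisenheimer adduct, loss of SO2), a base-only deprotection under which the aryl sulfate monoester anion and the cinnamamides should persist.

**Compound list**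

1 | 3,4-dihydroxybenzaldehyde | O=Cc1ccc(O)c(O)c1 | starting material
2 | 3-hydroxy-4-[(4-methoxybenzyl)oxy]benzaldehyde | O=Cc1ccc(OCc2ccc(OC)cc2)c(O)c1 | intermediate
3 | diethyl (2-amino-2-oxoethyl)phosphonate | CCOP(=O)(CC(N)=O)OCC | starting material
4 | (E)-3-{3-hydroxy-4-[(4-methoxybenzyl)oxy]phenyl}prop-2-enamide | NC(=O)/C=C/c1ccc(OCc2ccc(OC)cc2)c(O)c1 | intermediate
5 | 4-fluorobenzaldehyde | O=Cc1ccc(F)cc1 | starting material
6 | (E)-3-{3-(4-formylphenoxy)-4-[(4-methoxybenzyl)oxy]phenyl}prop-2-enamide | NC(=O)/C=C/c1ccc(OCc2ccc(OC)cc2)c(Oc2ccc(C=O)cc2)c1 | intermediate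
7 | malonic acid | OC(=O)CC(=O)O | starting material
8 | arylidenemalonic acid: 2-[(4-{5-[(E)-3-amino-3-oxoprop-1-enyl]-2-[(4-methoxybenzyl)oxy]phenoxy}phenyl)methylidene]propanedioic acid | NC(=O)/C=C/c1ccc(OCc2ccc(OC)cc2)c(Oc2ccc(C=C(C(=O)O)C(=O)O)cc2)c1 | intermediate
9 | (E)-3-(4-{5-[(E)-3-amino-3-oxoprop-1-enyl]-2-[(4-methoxybenzyl)oxy]phenoxy}phenyl)prop-2-enoic acid | NC(=O)/C=C/c1ccc(OCc2ccc(OC)cc2)c(Oc2ccc(/C=C/C(=O)O)cc2)c1 | intermediate
10 | propane-1,3-diamine | NCCCN | starting material
11 | N-(3-aminopropyl)-2-nitrobenzenesulfonamide | NCCCNS(=O)(=O)c1ccccc1[N+](=O)[O-] | intermediate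
12 | (E)-3-(4-{5-[(E)-3-amino-3-oxoprop-1-enyl]-2-[(4-methoxybenzyl)oxy]phenoxy}phenyl)-N-{3-[(2-nitrophenyl)sulfonylamino]propyl}prop-2-enamide | NC(=O)/C=C/c1ccc(OCc2ccc(OC)cc2)c(Oc2ccc(/C=C/C(=O)NCCCNS(=O)(=O)c3ccccc3[N+](=O)[O-])cc2)c1 | intermediate
13 | but-3-yn-1-ol | C#CCCO | starting material
14 | (E)-3-(4-{5-[(E)-3-amino-3-oxoprop-1-enyl]-2-[(4-methoxybenzyl)oxy]phenoxy}phenyl)-N-(3-{but-3-ynyl[(2-nitrophenyl)sulfonyl]amino}propyl)prop-2-enamide | NC(=O)/C=C/c1ccc(OCc2ccc(OC)cc2)c(Oc2ccc(/C=C/C(=O)NCCCN(CCC#C)S(=O)(=O)c3ccccc3[N+](=O)[O-])cc2)c1 | intermediate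
15 | macrocyclic (Z)-enamide: 24-membered ring of the target with C3=C4 unsaturation in the four-carbon chain, N-(2-nitrophenyl)sulfonyl on the central nitrogen, ring A 4-O-(4-methoxybenzyl) | O=C1/C=C/c2ccc(OCc3ccc(OC)cc3)c(c2)Oc2ccc(cc2)/C=C/C(=O)NCCCN(S(=O)(=O)c3ccccc3[N+](=O)[O-])CC/C=C\N1 | intermediate
16 | PMB-protected saturated macrolactam: as 15 with the four-carbon chain saturated | O=C1/C=C/c2ccc(OCc3ccc(OC)cc3)c(c2)Oc2ccc(cc2)/C=C/C(=O)NCCCN(S(=O)(=O)c3ccccc3[N+](=O)[O-])CCCCN1 | intermediate
17 | macrocyclic phenol: as 16 with free ring-A 4-hydroxyl | O=C1/C=C/c2ccc(O)c(c2)Oc2ccc(cc2)/C=C/C(=O)NCCCN(S(=O)(=O)c3ccccc3[N+](=O)[O-])CCCCN1 | intermediate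
18 | sodium salt of the ring-A 4-O-sulfate of 17 | O=C1/C=C/c2ccc(OS(=O)(=O)[O-])c(c2)Oc2ccc(cc2)/C=C/C(=O)NCCCN(S(=O)(=O)c3ccccc3[N+](=O)[O-])CCCCN1.[Na+] | intermediate
19 | CID124202369 | O=C1/C=C/c2ccc(OS(=O)(=O)O)c(c2)Oc2ccc(cc2)/C=C/C(=O)NCCCNCCCCN1 | target

**Step count and risks**

Total: 11 steps. Longest linear sequence: 10 steps (steps 1–4 and 6–11, from 1 to 19); step 5 is a one-step branch.

Step 8 (ring-closing hydroamidation, proposed new method). Catalyst turnover may stall at high dilution, and hydration of the vinylidene by the added water, alkyne dimerisation or intermolecular oligomerisation may outrun ring closure. The fallback uses known chemistry, sets out from 12 (with 13 as the source of the four-carbon unit) and returns at 15. But-3-yn-1-ol 13 is iodinated (N-iodosuccinimide, AgNO3 cat., acetone) to 4-iodobut-3-yn-1-ol F1, which is reduced with diimide (2-nitrobenzenesulfonyl hydrazide, Et3N) to (Z)-4-iodobut-3-en-1-ol F2. Mitsunobu alkylation of 12 with F2 (PPh3, DIAD, THF) gives the (Z)-vinyl iodide seco-amide F3. This is cyclised by copper-catalysed Goldberg-type N-vinylation of the primary amide (CuI, N,N'-dimethylethane-1,2-diamine, Cs2CO3, THF, 60 °C, high dilution), a ring closure with precedent for macrocyclic enamides, with retention of alkene geometry to give 15.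

Step 9 (ionic hydrogenation and ether acidolysis). The N-acyliminium ion may be captured by adventitious water before hydride transfer, which would hydrolyse the enamide and reopen the ring, or the 4-methoxybenzyl cation may alkylate the liberated phenol ring. The fallback sets out from 15 and makes no new compound (F0). The enamide alone is saturated by chelation-directed homogeneous hydrogenation ([Rh(cod)(dppb)]BF4, dppb = 1,4-bis(diphenylphosphino)butane, H2 1 atm, MeOH/CH2Cl2). The enamide carbonyl/alkene pair is the privileged binding site, so the cinnamoyl alkenes and the nitro group should be spared. This gives 16 as an isolated compound, and the ether is then cleaved separately (TFA, Et3SiH, CH2Cl2), returning to the route at 17.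

Step 11 (sulfonamide cleavage on the sulfated macrocycle). Reversible conjugate addition of the thiolate to the cinnamoyl groups may be hard to drive back on a sulfated substrate, and the zwitterionic product may be lost on separating it from thiol, disulfide and salts. The fallback sets out from 17 and returns at 19. The sulfonyl group is removed first (PhSH, K2CO3, DMF) to give the aminophenol macrocycle F4, an ordinary base that can be purified by extraction and in which thiol adducts can be reverted. The amine is re-masked as its 9-fluorenylmethyl carbamate F5 (Fmoc-OSu, NaHCO3, dioxane/H2O). The phenol is sulfated (SO3·pyridine, DMF; aq. NaHCO3) to the sodium sulfate F6. The carbamate is removed by base-induced β-elimination (piperidine, DMF; AcOH to pH 6), giving 19 with no thiol in the last step.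

Further compounds
F1 | step 8 | 4-iodobut-3-yn-1-ol | OCCC#CI
F2 | step 8 | (Z)-4-iodobut-3-en-1-ol | OCC/C=C\I
F3 | step 8 | (E)-3-(4-{5-[(E)-3-amino-3-oxoprop-1-enyl]-2-[(4-methoxybenzyl)oxy]phenoxy}phenyl)-N-(3-{[(Z)-4-iodobut-3-enyl][(2-nitrophenyl)sulfonyl]amino}propyl)prop-2-enamide | NC(=O)/C=C/c1ccc(OCc2ccc(OC)cc2)c(Oc2ccc(/C=C/C(=O)NCCCN(CC/C=C\I)S(=O)(=O)c3ccccc3[N+](=O)[O-])cc2)c1
F0 | step 9 | none | none
F4 | step 11 | aminophenol macrocycle (17 without the sulfonyl group) | O=C1/C=C/c2ccc(O)c(c2)Oc2ccc(cc2)/C=C/C(=O)NCCCNCCCCN1
F5 | step 11 | N-(9-fluorenylmethoxycarbonyl) derivative of F4 at the central nitrogen | O=C1/C=C/c2ccc(O)c(c2)Oc2ccc(cc2)/C=C/C(=O)NCCCN(C(=O)OCC3c4ccccc4-c4ccccc43)CCCCN1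
F6 | step 11 | sodium salt of the ring-A 4-O-sulfate of F5 | O=C1/C=C/c2ccc(OS(=O)(=O)[O-])c(c2)Oc2ccc(cc2)/C=C/C(=O)NCCCN(C(=O)OCC3c4ccccc4-c4ccccc43)CCCCN1.[Na+]
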